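## Retrosynthetic overview

1. Target ⇒ diepoxy triol + three angeloyl groups from angelic anhydride. The esters go on last, because the free hydroxyls are the handles for both epoxidations.
2. Diepoxy triol ⇒ dienyl triol. The two oxirane rings (ring C4–C5 and side-chain C10–C11) are closed together, last, by hydroxyl-directed epoxidation from C3–OH and C8–OH. The cyclohexane ring is never built; it comes from carvone.
3. Dienyl triol ⇒ bis-allyl ether C8H2–O–C(CH3)2–CH=CH2. Key step: a [2,3]-Wittig sigmatropic rearrangement forms the C8–C9 bond and the C8 carbinol centre and unveils C10=C11.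
4. Bis-allyl ether ⇒ allylic chloride (ring diol masked as acetonide) + 2-methylbut-3-en-2-ol (Williamson).
5. Chloro diol ⇒ (R)-carvone: ene-type chlorination of the isopropenyl group, Rubottom α'-hydroxylation (C2), Luche reduction (C3). C1 of carvone is the only bought stereocentre and controls all the others.

Assumption: the target is exactly the stereoisomer of the given SMILES, (1S,2S,3R,4S,5S,8S,10R) in the labels used here: ring C1 (bears the side chain), C2 and C3 (ester oxygens), C4 (methyl) and C5 (ring oxirane), C6 (CH2); side chain C7(=C14H2)–C8(O)–C9H2–C10(oxirane CH)–C11(CH3)2.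
Assumption: angelic anhydride is taken as a catalogue reagent.

## Route

Step 1
Reactants: 1 (R)-(−)-carvone
Product: 2 (5R)-5-(3-chloroprop-1-en-2-yl)-2-methylcyclohex-2-en-1-one (10-chlorocarvone)
Conditions: Ca(OCl)2, CO2 (dry ice), CH2Cl2/H2O, 0 °C
Reagents that add atoms: calcium hypochlorite, [Ca+2].[O-]Cl.[O-]Cl
Why: Ene-type allylic chlorination by HOCl (from Ca(OCl)2/CO2) occurs only at the electron-rich isopropenyl alkene, the enone alkene being deactivated, and no stereocentre is touched.

Step 2
Reactants: 2 10-chlorocarvone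
Product: 6 (5S,6S)-5-(3-chloroprop-1-en-2-yl)-6-hydroxy-2-methylcyclohex-2-en-1-one, via lithium dienolate 3 (not isolated), via trimethylsilyl dienol ether 4 (not isolated), via silyloxy ketone 5 (not isolated)
Conditions: LiN(iPr)2, TMSCl, THF, −78 °C; evaporate, CH2Cl2; mCPBA, −20 → 0 °C; then 1 M HCl/THF, 0 °C
Reagents that add atoms: mCPBA, OOC(=O)c1cccc(Cl)c1
Why: Kinetic α'-deprotonation and silylation give the cross-conjugated silyl dienol ether, and its Rubottom oxidation takes place at the enol-ether alkene on the face anti to the neighbouring C1 substituent, setting the C2 oxygen trans to the side chain, while the chloromethyl-deactivated alkene is left.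

Step 3
Reactants: 6 trans-hydroxy enone
Product: 7 (1S,2S,6S)-6-(3-chloroprop-1-en-2-yl)-3-methylcyclohex-3-ene-1,2-diol
Conditions: NaBH4, CeCl3·7H2O, MeOH, −78 → −20 °C
Reagents that add atoms: none
Why: Luche 1,2-reduction with axial hydride delivery to the half-chair enone gives the equatorial C3 alcohol, trans to C2–OH and cis to the C1 substituent (all-equatorial triad), without touching the allylic chloride.

Step 4
Reactants: 7 chloro diol
Product: 8 (3aS,4S,7aS)-4-(3-chloroprop-1-en-2-yl)-2,2,7-trimethyl-3a,4,5,7a-tetrahydro-2H-1,3-benzodioxole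
Conditions: 2-methoxypropene, PPTS (cat.), CH2Cl2, 0 °C → rt
Reagents that add atoms: 2-methoxypropene, COC(C)=C
Why: Kinetic acid-catalysed acetalisation closes the trans-fused dioxolane on the diequatorial diol, so that neither hydroxyl can alkylate the allylic chloride intramolecularly under the basic conditions that follow.

Step 5
Reactants: 8 chloro acetonide; 9 2-methylbut-3-en-2-ol
Product: 11 (3aS,4S,7aS)-2,2,7-trimethyl-4-{3-[(2-methylbut-3-en-2-yl)oxy]prop-1-en-2-yl}-3a,4,5,7a-tetrahydro-2H-1,3-benzodioxole, via sodium 2-methylbut-3-en-2-olate 10 (not isolated)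
Conditions: NaH, 9 (3 equiv), THF/DMF, 0 °C → rt; then 8, Bu4NI (cat.), 40 °C
Reagents that add atoms: none
Why: Williamson ether synthesis in which the tertiary alkoxide displaces the primary allylic chloride (SN2; the SN2' path gives the same product) under iodide catalysis, the chloride having no β-hydrogen to eliminate and no stereocentre being involved.

Step 6
Reactants: 11 bis-allyl ether
Product: 15 (1S,2S,6S)-6-[(3S)-3-hydroxy-6-methylhepta-1,5-dien-2-yl]-3-methylcyclohex-3-ene-1,2-diol, via C8-lithiated ether 12 (not isolated), via lithium alkoxide 13 (not isolated), via acetonide alcohol 14 (not isolated)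
Conditions: n-BuLi (1.5 equiv), THF, −78 → −20 °C; then AcOH/H2O (4:1), 40 °C
Reagents that add atoms: none
Why: [2,3]-Wittig sigmatropic rearrangement in which n-BuLi deprotonates C8 (the only CH2 that is both allylic and next to oxygen), the five-membered envelope transition state bonds C8 to the vinyl terminus C9 while O–C11 breaks and C10=C11 forms, the allyl unit reaching the C8 face away from the oxygenated C2 branch of the ring (C1–H eclipsing C7=C14, lithium held by the C2 acetal oxygen) to give 8S, and the acidic quench then hydrolyses the strained trans-fused acetonide.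

Step 7
Reactants: 15 dienyl triol
Product: 16 (1R,2R,3S,4S,6S)-4-{(3S)-4-[(2R)-3,3-dimethyloxiran-2-yl]-3-hydroxybut-1-en-2-yl}-1-methyl-7-oxabicyclo[4.1.0]heptane-2,3-diol
Conditions: Mo(CO)6 (10 mol %), t-BuOOH (2.5 equiv, decane), Na2HPO4, 1,2-dichloroethane, 60 °C
Reagents that add atoms: tert-butyl hydroperoxide, CC(C)(C)OO
Why: Hydroxyl-directed epoxidation through molybdenum alkoxide–alkylperoxide complexes, in which C3–OH delivers oxygen to its own face of the ring alkene (oxirane cis to C3–O) and C8–OH delivers to C10=C11 through a chair transition state with the C7 substituent equatorial (1,3-syn, 10R), while molybdenum, unlike vanadium, favours homoallylic and electron-rich trisubstituted alkenes and so leaves the allylic 1,1-disubstituted C7=C14.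

Step 8
Reactants: 16 diepoxy triol; 17 angelic anhydride ((2Z)-2-methylbut-2-enoic anhydride)
Product: 19 CNP0258231.3 (1S,2R,3S,4S,6S)-4-{(3S)-4-[(2R)-3,3-dimethyloxiran-2-yl]-3-{[(2Z)-2-methylbut-2-enoyl]oxy}but-1-en-2-yl}-1-methyl-7-oxabicyclo[4.1.0]heptane-2,3-diyl bis[(2Z)-2-methylbut-2-enoate], via trilithium trialkoxide 18 (not isolated)
Conditions: LiN(SiMe3)2 (3.0 equiv), THF, −78 °C; then 17 (4.5 equiv), −78 → 0 °C; aq. NH4Cl
Reagents that add atoms: angelic anhydride, C/C=C(/C)C(=O)OC(=O)/C(C)=C\C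
Why: Stereoconservative angeloylation by nucleophilic acyl substitution, in which each of the three lithium alkoxides takes one angeloyl group from its own molecule of 17 (three molecules used up in all). No nucleophilic amine catalyst or acid is present, so the Z geometry and both oxiranes are kept; the C3 alkoxide is cis to the ring oxirane and cannot undergo Payne rearrangement, and no stereocentre is touched.

## Compound list

1 | (R)-(−)-carvone | C=C(C)[C@@H]1CC=C(C)C(=O)C1 | starting material
2 | (5R)-5-(3-chloroprop-1-en-2-yl)-2-methylcyclohex-2-en-1-one | C=C(CCl)[C@@H]1CC=C(C)C(=O)C1 | intermediate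
3 | lithium (3R)-3-(3-chloroprop-1-en-2-yl)-6-methylcyclohexa-1,5-dien-1-olate | C=C(CCl)[C@@H]1CC=C(C)C([O-])=C1.[Li+] | intermediate
4 | {[(3R)-3-(3-chloroprop-1-en-2-yl)-6-methylcyclohexa-1,5-dien-1-yl]oxy}trimethylsilane | C=C(CCl)[C@@H]1CC=C(C)C(O[Si](C)(C)C)=C1 | intermediate
5 | (5S,6S)-5-(3-chloroprop-1-en-2-yl)-2-methyl-6-[(trimethylsilyl)oxy]cyclohex-2-en-1-one | C=C(CCl)[C@@H]1CC=C(C)C(=O)[C@H]1O[Si](C)(C)C | intermediate
6 | (5S,6S)-5-(3-chloroprop-1-en-2-yl)-6-hydroxy-2-methylcyclohex-2-en-1-one | C=C(CCl)[C@@H]1CC=C(C)C(=O)[C@H]1O | intermediate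
7 | (1S,2S,6S)-6-(3-chloroprop-1-en-2-yl)-3-methylcyclohex-3-ene-1,2-diol | C=C(CCl)[C@@H]1CC=C(C)[C@H](O)[C@H]1O | intermediate
8 | (3aS,4S,7aS)-4-(3-chloroprop-1-en-2-yl)-2,2,7-trimethyl-3a,4,5,7a-tetrahydro-2H-1,3-benzodioxole | C=C(CCl)[C@@H]1CC=C(C)[C@@H]2OC(C)(C)O[C@@H]12 | intermediate
9 | 2-methylbut-3-en-2-ol | C=CC(C)(C)O | starting material
10 | sodium 2-methylbut-3-en-2-olate | C=CC(C)(C)[O-].[Na+] | intermediate
11 | (3aS,4S,7aS)-2,2,7-trimethyl-4-{3-[(2-methylbut-3-en-2-yl)oxy]prop-1-en-2-yl}-3a,4,5,7a-tetrahydro-2H-1,3-benzodioxole | C=CC(C)(C)OCC(=C)[C@@H]1CC=C(C)[C@@H]2OC(C)(C)O[C@@H]12 | intermediate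
12 | C8-lithiated derivative of 11 (α-alkoxy allyllithium, configuration at the lithiated carbon labile) | C=CC(C)(C)OC([Li])C(=C)[C@@H]1CC=C(C)[C@@H]2OC(C)(C)O[C@@H]12 | intermediate
13 | lithium (3S)-6-methyl-2-[(3aS,4S,7aS)-2,2,7-trimethyl-3a,4,5,7a-tetrahydro-2H-1,3-benzodioxol-4-yl]hepta-1,5-dien-3-olate | C=C([C@H](CC=C(C)C)[O-])[C@@H]1CC=C(C)[C@@H]2OC(C)(C)O[C@@H]12.[Li+] | intermediate
14 | (3S)-6-methyl-2-[(3aS,4S,7aS)-2,2,7-trimethyl-3a,4,5,7a-tetrahydro-2H-1,3-benzodioxol-4-yl]hepta-1,5-dien-3-ol | C=C([C@H](CC=C(C)C)O)[C@@H]1CC=C(C)[C@@H]2OC(C)(C)O[C@@H]12 | intermediate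
15 | (1S,2S,6S)-6-[(3S)-3-hydroxy-6-methylhepta-1,5-dien-2-yl]-3-methylcyclohex-3-ene-1,2-diol | C=C([C@H](CC=C(C)C)O)[C@@H]1CC=C(C)[C@H](O)[C@H]1O | intermediate
16 | (1R,2R,3S,4S,6S)-4-{(3S)-4-[(2R)-3,3-dimethyloxiran-2-yl]-3-hydroxybut-1-en-2-yl}-1-methyl-7-oxabicyclo[4.1.0]heptane-2,3-diol | C=C([C@H](C[C@H]1OC1(C)C)O)[C@@H]1C[C@@H]2O[C@]2(C)[C@H](O)[C@H]1O | intermediate
17 | angelic anhydride, (2Z)-2-methylbut-2-enoic anhydride | C/C=C(/C)C(=O)OC(=O)/C(C)=C\C | starting material
18 | trilithium trialkoxide of 16 (all three hydroxyls deprotonated, configuration as in 16) | C=C([C@H](C[C@H]1OC1(C)C)[O-])[C@@H]1C[C@@H]2O[C@]2(C)[C@H]([O-])[C@H]1[O-].[Li+].[Li+].[Li+] | intermediate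
19 | CNP0258231.3, (1S,2R,3S,4S,6S)-4-{(3S)-4-[(2R)-3,3-dimethyloxiran-2-yl]-3-{[(2Z)-2-methylbut-2-enoyl]oxy}but-1-en-2-yl}-1-methyl-7-oxabicyclo[4.1.0]heptane-2,3-diyl bis[(2Z)-2-methylbut-2-enoate] | C=C([C@H](C[C@H]1OC1(C)C)OC(=O)/C(C)=C\C)[C@@H]1C[C@@H]2O[C@]2(C)[C@H](OC(=O)/C(C)=C\C)[C@H]1OC(=O)/C(C)=C\C | target

## Step count and risks

Total step count: 8. Longest linear sequence: 8 steps, from (R)-carvone 1 (9 and 17 are bought).

The three steps most likely to fail:

**Step 6.** The facial selectivity at C8 rests on a remote ring stereocentre and is expected to be only moderate. The sense predicted above is a conformational argument, and the C8 epimers would be separated at the stage of 15. [1,2]- and [1,4]-shifts can also compete if the temperature rises. The fallback sets out from 11 and comes back at 14. The rearrangement is quenched with aqueous NH4Cl instead of acetic acid, so that acetonide alcohol 14 and its C8 epimer, 8-epi acetonide alcohol F1, can be separated on silica. F1 is then inverted at C8 by a Mitsunobu reaction (4-nitrobenzoic acid, PPh3, DIAD, THF, 0 °C; SN2 with inversion) to the (8S)-4-nitrobenzoate F2. Methanolysis (K2CO3, MeOH) releases 14, which is hydrolysed to 15 as in step 6. C8 is then fixed by a stereospecific substitution, not by the rearrangement.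

**Step 7.** Three things can go wrong: the allylic C7=C14 alkene may be attacked as well; the 1,3-syn preference at C10 is an extrapolation from the chair model to molybdenum; and the Lewis-acidic medium could let C8–OH open the new oxirane at C11. The fallback sets out from 15 and comes back at 16. Metal-alkoxide delivery is given up for a peracid: mCPBA (2.1 equiv, NaHCO3, CH2Cl2, −20 °C) takes the two electron-rich trisubstituted alkenes and leaves the 1,1-disubstituted C7=C14 on electronic grounds. The ring oxirane still forms cis to C3–OH (Henbest hydrogen-bond direction). The side-chain oxirane forms with only weak hydrogen-bond bias from C8–OH, so the unwanted 10-epi diepoxy triol F3 is removed by chromatography before 16 goes on.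

**Step 8.** Three hindered secondary hydroxyls (C3–OH next to the quaternary oxirane carbon, C2–OH flanked on both sides) must all be acylated by a hindered anhydride. Any amide base left over can γ-deprotonate an angelate already formed and scramble its geometry to the tiglate. The fallback sets out from 16 and comes back at 19. Instead of transferring preformed angeloyl groups, the three Z-alkenes are built on the esters. Compound 16 is acylated with 2-[bis(2,2,2-trifluoroethoxy)phosphoryl]propanoic acid (EDC·HCl, DMAP, CH2Cl2) to the tris(phosphonopropanoate) F4. A threefold Still–Gennari olefination (KN(SiMe3)2, 18-crown-6, THF, −78 °C, acetaldehyde) then gives the three (Z)-2-methylbut-2-enoates of 19.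

## Further compounds

F1 | step 6 | 8-epi acetonide alcohol, (3R)-6-methyl-2-[(3aS,4S,7aS)-2,2,7-trimethyl-3a,4,5,7a-tetrahydro-2H-1,3-benzodioxol-4-yl]hepta-1,5-dien-3-ol | C=C([C@@H](CC=C(C)C)O)[C@@H]1CC=C(C)[C@@H]2OC(C)(C)O[C@@H]12
F2 | step 6 | (8S)-4-nitrobenzoate, (3S)-6-methyl-2-[(3aS,4S,7aS)-2,2,7-trimethyl-3a,4,5,7a-tetrahydro-2H-1,3-benzodioxol-4-yl]hepta-1,5-dien-3-yl 4-nitrobenzoate | C=C([C@H](CC=C(C)C)OC(=O)c1ccc(cc1)[N+](=O)[O-])[C@@H]1CC=C(C)[C@@H]2OC(C)(C)O[C@@H]12
F3 | step 7 | 10-epi diepoxy triol, (1R,2R,3S,4S,6S)-4-{(3S)-4-[(2S)-3,3-dimethyloxiran-2-yl]-3-hydroxybut-1-en-2-yl}-1-methyl-7-oxabicyclo[4.1.0]heptane-2,3-diol | C=C([C@H](C[C@@H]1OC1(C)C)O)[C@@H]1C[C@@H]2O[C@]2(C)[C@H](O)[C@H]1O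
F4 | step 8 | tris(phosphonopropanoate), the tris{2-[bis(2,2,2-trifluoroethoxy)phosphoryl]propanoate} of 16 (ring and side-chain configuration as in 16, phosphonate α-carbons unspecified) | C=C([C@H](C[C@H]1OC1(C)C)OC(=O)C(C)P(=O)(OCC(F)(F)F)OCC(F)(F)F)[C@@H]1C[C@@H]2O[C@]2(C)[C@H](OC(=O)C(C)P(=O)(OCC(F)(F)F)OCC(F)(F)F)[C@H]1OC(=O)C(C)P(=O)(OCC(F)(F)F)OCC(F)(F)F
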